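The vessel is closed and stirred, and each flask starts from substrate seeded with a little target.

    substrate → target (k1 = 1.95 × 10⁻⁴ min⁻¹, Ea1 = 112 kJ mol⁻¹)
    substrate + target → side product (k2 = 0.0412 L mol⁻¹ min⁻¹, Ea2 = 62.0 kJ mol⁻¹)
    substrate + target → 2 target (k3 = 6.84 L mol⁻¹ min⁻¹, Ea3 = 52.0 kJ mol⁻¹)
    target ⇌ isomer of the product (K4 = 4250, k4 = 0.0106 min⁻¹, Ea4 = 90.0 kJ mol⁻¹, ΔH4 = −42.0 kJ mol⁻¹)
    (constants at 25 °C)

| flask | substrate | target | temperature | time | remark |
|---|---|---|---|---|---|
| east | 0.061 M | 0.305 mM | 50 °C | 15 h |  |
| south | 0.061 M | 0.305 mM | 25 °C | 15 h |  |
| north | 0.061 M | 0.305 mM |  | 15 h | at 0 °C until 5.0 h, from then on at 50 °C |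
| south-east | 0.061 M | 0.305 mM | 0 °C | 15 h |  |

- in percentages every species weighs as the substrate in it: one side product counts as two
- at 25 °C the constants are as listed, elsewhere as the activation energies and enthalpies make them

- the best flask by share of target in all that became target or side product or isomer of the product; "all alike" if 1.5 percentage points covers them all (east / south / north / south-east / all alike)
- share of target in all that became target or side product or isomer of the product, east
- share of target in all that became target or side product or isomer of the product, south
- share of target in all that became target or side product or isomer of the product, north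
- share of target in all that became target or side product or isomer of the product, south-east

The reckoning starts in south-east, at 0 °C. On the first rung is autocatalysis, with constant k_a = 1.00 L mol⁻¹ min⁻¹. It puts t_m, the moment when substrate and target are equal, at ln(substrate charge/target charge)/(k_a × total charge) = 1.44 h. The plain conversion of substrate to target, with constant 3.12 × 10⁻⁶ min⁻¹, starts at 1.02% of the seeded rate, so it is dropped. Side product is a small correction: with its constant k_s = 0.00418 L mol⁻¹ min⁻¹, the double-counted share is c = 0.829%.

On the next rung is isomerisation, with k_i = 3.82 × 10⁻⁴ min⁻¹ and a half-life of 30.2 h. That is longer than t_m, so target can be treated as born at t_m. The carried quantity is the survival S, the part of target born at t_m that has not isomerised by time t: S = exp(−k_i(t − t_m)). At 15 h it is 73.3%, and the correction c brings the reckoned share in south-east to 72.7%. The backward run is ignored there, with equilibrium constant K = 20000.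

Warmer flasks have a floor, the equilibrium share of target, about the reciprocal of K, and S sits on top of it. At 50 °C, k_h = 0.176 min⁻¹ gives a half-life of 3.94 min, shorter than the time east spends there and the stretch north spends there. So both flasks are reckoned at the floor, with K = 1150, at 0.0872%. South, floor plus S, reckons to 0.0317%. South-east therefore leads this reckoning, as kinetic control against thermodynamic control.

The forecast names south-east and gives 0.086% for east, 0.031% for south, 0.087% for north and 72.6% for south-east, where “roughly three quarters survives”. The reckoning above gives 72.7% for south-east, 0.0872% for east and north and 0.0317% for south, beside the forecast's figures.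

The simulation names south-east, with 0.0858% for east, 0.0314% for south, 0.0865% for north and 72.7% for south-east. In south-east at 1.45 h, target's half-life toward the isomer, by the forward rate alone, is 30 h, shorter than the 91 h toward side product but longer than the run of 15 h. At the end south-east holds 73.1% target beside 26.6% isomer of the product, where S was reckoned at 73.3%. For the same flask left until 2.5 d, S becomes 26.1%, and that flask shows a target share of 25.9%, with isomer of the product at 73.6%.

The constants used here belong to no real substance; the run is a simulation.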